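The runs were computed with made-up constants; noise was put on by code.

I will freeze one number for this flask, the level of target where its curve stops climbing, and reckon from that.

| setting | Saturday's | flask |
|---|---|---|
| substrate | 0.10 M | 0.10 M |
| remark | the very flask that is asked about, followed so far |  |
| time |  | 3.0 min |

- Saturday's (time / s: target / %): 10.0: 27; 15.0: 32; 20.0: 34; 25.0: 43; 30.0: 41; 40.0: 41; 50.0: 49

(each reading ± 2 percentage points)

- what was read earlier has a scatter of 2 percentage points, one standard deviation
- on the list of suspects stand: substrate -> side product; substrate -> target; target <-> isomer of the product

- the moment within 3.0 min at which there is most target
- the amount of target, in percent of the substrate charged, at that time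

Which number exactly? It is Y, the mean of the target readings from 25.0 s to 50.0 s: 43.5%, with a scatter of the mean of 1 percentage point.

But the last reading is the highest; is target not still rising? That reading stands 5.5 points above Y, against a scatter of 2 points for one reading. Yet the first reading of the stretch is higher than the two after it, so I read no steady climb.

Why expect a maximum at all? Target is an intermediate here if the suspected step to the isomer runs: its maximum comes where making and net draining balance, and there the curve is flat.

And the time? The readings do not place it closely. I commit to the middle of the flat stretch, tm = 0.625 min, with about Y as the amount.

The forecast differs from my reckoning. It gives 47% at 1.2 min, on the ground that, if the step to the isomer occurs, “target should peak soon after substrate runs out”.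

The flask gives 45.4% at 0.719 min, which is 1.9 points above Y; the forecast's time is later than this.

    substrate → side product (k = 0.00250 s⁻¹)
    substrate → target (k = 0.0300 s⁻¹)
    target ⇌ isomer of the product (K = 5.60, k = 0.0180 s⁻¹)

At that maximum, substrate still stands at 24.6% and isomer at 24.2%. Each step of the scheme has one reactant, so I carry Y unchanged, as a percentage of the charge, to a neighbour flask charged with 0.040 M of substrate. That neighbour reaches 45.4%, and at 3.00 min it holds 73.8% as isomer of the product.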